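**Retrosynthetic overview**
1. Target 15 ⇐ penta-O-benzyl ether 14 (hydrogenolysis last); the lower C3–OH comes from cis-selective hydride reduction of flavan-3-one 13.
2. Key disconnection, lower C4–C4a: 13 ⇐ aryl propargyl ether 12. The terminal alkyne is oxidised to an α-oxo gold carbene (an electrophilic α-keto carbon, enolonium-type) that attacks the nucleophilic ring D. Both carbons ortho to the ether oxygen are equivalent, so only the 4→6 linkage can form.
3. 12 ⇐ triol 7 + (R)-propargylic alcohol 10 (Mitsunobu inversion sets lower C2; 10 from lipase resolution), then benzylation.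
4. 7 ⇐ phloroglucinol + (2S)-flavan-4-ol 5 (Friedel–Crafts, sets upper C4 trans to C2); 5 ⇐ rac-flavanone 4 (transfer-hydrogenation kinetic resolution) ⇐ 1 + 2.
5. Ring order: upper ring C (step 1) → ring D attached (step 3) → lower pyran ring F closed last (step 8).

Assumption: the SMILES is read as (2S,4R)-7,4'-dihydroxyflavan (2,4-trans) joined from C4 to C6 of (2R,3R)-epiafzelechin; 1, 2, 6 and all reagents are bought.

**Step 1**
Reactants: 1 1-[4-(benzyloxy)-2-hydroxyphenyl]ethan-1-one; 2 4-(benzyloxy)benzaldehyde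
Product: 4 rac-7-(benzyloxy)-2-[4-(benzyloxy)phenyl]chroman-4-one, via chalcone 3 (not isolated)
Conditions: KOH (aq.), EtOH, rt; then AcOH to pH 6, NaOAc, reflux
Reagents that add atoms: none
Why: Claisen–Schmidt aldol condensation gives the 2'-hydroxychalcone with loss of water, and this closes under buffered reflux by reversible intramolecular oxa-Michael addition to the flavanone (upper ring C); C2 is left racemic here.

**Step 2**
Reactants: 4 rac-7-(benzyloxy)-2-[4-(benzyloxy)phenyl]chroman-4-one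
Product: 5 (2S,4S)-7-(benzyloxy)-2-[4-(benzyloxy)phenyl]chroman-4-ol
Conditions: RuCl[(S,S)-TsDPEN](p-cymene) (1 mol %), HCO2H/Et3N 5:2, EtOAc, rt, stopped near 50 % conversion
Reagents that add atoms: none
Why: Noyori asymmetric transfer hydrogenation run as a kinetic resolution: the (S,S)-catalyst gives the (4S) benzylic alcohol, and this is the favoured cis hydride delivery only for the (2S)-flavanone, so (2S,4S)-5 forms and (R)-4 is left behind, which fixes upper C2.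

**Step 3**
Reactants: 5 (2S,4S)-7-(benzyloxy)-2-[4-(benzyloxy)phenyl]chroman-4-ol; 6 phloroglucinol (5 equiv)
Product: 7 2-{(2S,4R)-7-(benzyloxy)-2-[4-(benzyloxy)phenyl]chroman-4-yl}benzene-1,3,5-triol
Conditions: p-TsOH·H2O (10 mol %), THF/CH2Cl2, 0 °C to rt
Reagents that add atoms: none
Why: Friedel–Crafts alkylation with loss of water: acid ionises the benzylic alcohol to the 7-alkoxy-stabilised flavan-4-yl cation, and quasi-axial attack of the symmetric phenol anti to the equatorial 2-aryl group gives the 2,4-trans (4R) adduct, independent of the C4 configuration of 5.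

**Step 4**
Reactants: 2 4-(benzyloxy)benzaldehyde
Product: 9 rac-1-[4-(benzyloxy)phenyl]prop-2-yn-1-yl acetate, via magnesium alkoxide 8 (not isolated)
Conditions: HC≡CMgBr, THF, 0 °C; then Ac2O, 0 °C to rt
Reagents that add atoms: ethynylmagnesium bromide (C#C[Mg]Br); acetic anhydride (CC(=O)OC(C)=O)
Why: Grignard 1,2-addition of the acetylide to the aldehyde, followed by acetylation of the magnesium alkoxide in the same flask, gives the racemic propargylic acetate.

**Step 5**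
Reactants: 9 rac-1-[4-(benzyloxy)phenyl]prop-2-yn-1-yl acetate
Product: 10 (R)-1-[4-(benzyloxy)phenyl]prop-2-yn-1-ol
Conditions: immobilised Candida antarctica lipase B, n-BuOH (3 equiv), MTBE, 35 °C, to 50 % conversion
Reagents that add atoms: none
Why: Lipase-catalysed enantioselective alcoholysis (kinetic resolution): by the Kazlauskas rule (aryl large, ethynyl medium) only the (R)-acetate is cleaved, giving (R)-10 and leaving (S)-9.

**Step 6**
Reactants: 7 2-{(2S,4R)-7-(benzyloxy)-2-[4-(benzyloxy)phenyl]chroman-4-yl}benzene-1,3,5-triol; 10 (R)-1-[4-(benzyloxy)phenyl]prop-2-yn-1-ol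
Product: 11 2-{(2S,4R)-7-(benzyloxy)-2-[4-(benzyloxy)phenyl]chroman-4-yl}-5-{[(S)-1-[4-(benzyloxy)phenyl]prop-2-yn-1-yl]oxy}benzene-1,3-diol
Conditions: PPh3, DIAD, toluene/THF, −20 to 0 °C
Reagents that add atoms: none
Why: Mitsunobu etherification with inversion converts (R)-10 into the (S)-ether (the future lower C2, R once the ring is closed); the bulky oxyphosphonium is taken by the only unhindered hydroxyl of 7 (para to the flavanyl group), and the symmetric ring D of 11 shows as a 2H singlet.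

**Step 7**
Reactants: 11 2-{(2S,4R)-7-(benzyloxy)-2-[4-(benzyloxy)phenyl]chroman-4-yl}-5-{[(S)-1-[4-(benzyloxy)phenyl]prop-2-yn-1-yl]oxy}benzene-1,3-diol
Product: 12 (2S,4R)-7-(benzyloxy)-2-[4-(benzyloxy)phenyl]-4-[2,6-bis(benzyloxy)-4-{[(S)-1-[4-(benzyloxy)phenyl]prop-2-yn-1-yl]oxy}phenyl]chroman
Conditions: BnBr, K2CO3, DMF, rt
Reagents that add atoms: benzyl bromide (BrCc1ccccc1)
Why: Williamson etherification of the two remaining phenols removes the O–H bonds that could intercept the carbene in step 8; the weak base does not touch the propargylic centre.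

**Step 8**
Reactants: 12 (2S,4R)-7-(benzyloxy)-2-[4-(benzyloxy)phenyl]-4-[2,6-bis(benzyloxy)-4-{[(S)-1-[4-(benzyloxy)phenyl]prop-2-yn-1-yl]oxy}phenyl]chroman
Product: 13 (2R)-5,7-bis(benzyloxy)-2-[4-(benzyloxy)phenyl]-6-{(2S,4R)-7-(benzyloxy)-2-[4-(benzyloxy)phenyl]chroman-4-yl}chroman-3-one
Conditions: Me4tBuXPhosAuNTf2 (5 mol %), 2,6-dichloropyridine N-oxide (1.3 equiv), ClCH2CH2Cl, rt, 0.05 M
Reagents that add atoms: 2,6-dichloropyridine N-oxide ([O-][n+]1c(Cl)cccc1Cl)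
Why: Key step, a gold-catalysed alkyne oxidation: the N-oxide adds to the internal carbon of the alkyne activated by cationic monovalent gold, and N–O cleavage gives an α-oxo gold carbene whose carbon (normally the nucleophilic α-carbon of the ketone) attacks nucleophilic ring D ortho to the ether oxygen in an intramolecular aromatic substitution; the two ortho carbons are equivalent, so only the 4→6-linked chroman-3-one forms, and the neutral conditions leave C2 intact.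

**Step 9**
Reactants: 13 (2R)-5,7-bis(benzyloxy)-2-[4-(benzyloxy)phenyl]-6-{(2S,4R)-7-(benzyloxy)-2-[4-(benzyloxy)phenyl]chroman-4-yl}chroman-3-one (used at once)
Product: 14 (2R,3R)-5,7-bis(benzyloxy)-2-[4-(benzyloxy)phenyl]-6-{(2S,4R)-7-(benzyloxy)-2-[4-(benzyloxy)phenyl]chroman-4-yl}chroman-3-ol
Conditions: LiBH(s-Bu)3, THF, −78 °C; H2O work-up
Reagents that add atoms: none
Why: Substrate-controlled ketone reduction: the bulky hydride adds to the face opposite the 2-aryl group, giving the 2,3-cis (3R) alcohol; any C2 epimer carried from step 6 is a diastereomer and is removed here.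

**Step 10**
Reactants: 14 (2R,3R)-5,7-bis(benzyloxy)-2-[4-(benzyloxy)phenyl]-6-{(2S,4R)-7-(benzyloxy)-2-[4-(benzyloxy)phenyl]chroman-4-yl}chroman-3-ol
Product: 15 (2R,3R)-6-[(2S,4R)-7-hydroxy-2-(4-hydroxyphenyl)chroman-4-yl]-2-(4-hydroxyphenyl)chroman-3,5,7-triol
Conditions: H2 (1 atm), Pd(OH)2/C, THF/MeOH, rt
Reagents that add atoms: none
Why: Catalytic hydrogenolysis cleaves the five benzyl ethers under neutral conditions that leave the interflavan bond, both pyran rings and all four stereocentres untouched.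

**Compound list**
1 | 1-[4-(benzyloxy)-2-hydroxyphenyl]ethan-1-one | CC(=O)c1ccc(OCc2ccccc2)cc1O | starting material
2 | 4-(benzyloxy)benzaldehyde | O=Cc1ccc(OCc2ccccc2)cc1 | starting material
3 | (E)-1-[4-(benzyloxy)-2-hydroxyphenyl]-3-[4-(benzyloxy)phenyl]prop-2-en-1-one | O=C(/C=C/c1ccc(OCc2ccccc2)cc1)c1ccc(OCc2ccccc2)cc1O | intermediate
4 | rac-7-(benzyloxy)-2-[4-(benzyloxy)phenyl]chroman-4-one | O=C1CC(c2ccc(OCc3ccccc3)cc2)Oc2cc(OCc3ccccc3)ccc12 | intermediate
5 | (2S,4S)-7-(benzyloxy)-2-[4-(benzyloxy)phenyl]chroman-4-ol | c1ccccc1COc1ccc([C@@H]2C[C@H](O)c3ccc(OCc4ccccc4)cc3O2)cc1 | intermediate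
6 | phloroglucinol (benzene-1,3,5-triol) | Oc1cc(O)cc(O)c1 | starting material
7 | 2-{(2S,4R)-7-(benzyloxy)-2-[4-(benzyloxy)phenyl]chroman-4-yl}benzene-1,3,5-triol | c1ccccc1COc1ccc([C@@H]2C[C@@H](c3c(O)cc(O)cc3O)c3ccc(OCc4ccccc4)cc3O2)cc1 | intermediate
8 | bromomagnesium 1-[4-(benzyloxy)phenyl]prop-2-yn-1-olate (racemic) | C#CC(O[Mg]Br)c1ccc(OCc2ccccc2)cc1 | intermediate
9 | rac-1-[4-(benzyloxy)phenyl]prop-2-yn-1-yl acetate | C#CC(OC(C)=O)c1ccc(OCc2ccccc2)cc1 | intermediate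
10 | (R)-1-[4-(benzyloxy)phenyl]prop-2-yn-1-ol | C#C[C@@H](O)c1ccc(OCc2ccccc2)cc1 | intermediate
11 | 2-{(2S,4R)-7-(benzyloxy)-2-[4-(benzyloxy)phenyl]chroman-4-yl}-5-{[(S)-1-[4-(benzyloxy)phenyl]prop-2-yn-1-yl]oxy}benzene-1,3-diol | c1ccccc1COc1ccc([C@@H]2C[C@@H](c3c(O)cc(O[C@@H](C#C)c4ccc(OCc5ccccc5)cc4)cc3O)c3ccc(OCc4ccccc4)cc3O2)cc1 | intermediate
12 | (2S,4R)-7-(benzyloxy)-2-[4-(benzyloxy)phenyl]-4-[2,6-bis(benzyloxy)-4-{[(S)-1-[4-(benzyloxy)phenyl]prop-2-yn-1-yl]oxy}phenyl]chroman | c1ccccc1COc1ccc([C@@H]2C[C@@H](c3c(OCc4ccccc4)cc(O[C@@H](C#C)c4ccc(OCc5ccccc5)cc4)cc3OCc3ccccc3)c3ccc(OCc4ccccc4)cc3O2)cc1 | intermediate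
13 | (2R)-5,7-bis(benzyloxy)-2-[4-(benzyloxy)phenyl]-6-{(2S,4R)-7-(benzyloxy)-2-[4-(benzyloxy)phenyl]chroman-4-yl}chroman-3-one | c1ccccc1COc1ccc([C@@H]2C[C@@H](c3c(OCc4ccccc4)cc4c(c3OCc3ccccc3)CC(=O)[C@@H](c3ccc(OCc5ccccc5)cc3)O4)c3ccc(OCc4ccccc4)cc3O2)cc1 | intermediate
14 | (2R,3R)-5,7-bis(benzyloxy)-2-[4-(benzyloxy)phenyl]-6-{(2S,4R)-7-(benzyloxy)-2-[4-(benzyloxy)phenyl]chroman-4-yl}chroman-3-ol | c1ccccc1COc1ccc([C@@H]2C[C@@H](c3c(OCc4ccccc4)cc4c(c3OCc3ccccc3)C[C@@H](O)[C@@H](c3ccc(OCc5ccccc5)cc3)O4)c3ccc(OCc4ccccc4)cc3O2)cc1 | intermediate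
15 | (2R,3R)-6-[(2S,4R)-7-hydroxy-2-(4-hydroxyphenyl)chroman-4-yl]-2-(4-hydroxyphenyl)chroman-3,5,7-triol | Oc1ccc([C@@H]2C[C@@H](c3c(O)cc4c(c3O)C[C@@H](O)[C@@H](c3ccc(O)cc3)O4)c3ccc(O)cc3O2)cc1 | target

**Step count**
Total: 10 steps. Longest linear sequence: 8 steps (1, 2, 3, 6, 7, 8, 9, 10); steps 4 and 5 form the side arm.

**Three steps most likely to fail**

Step 8. The electron-rich ring D may add directly to the gold-activated alkyne (6-endo hydroarylation) faster than the N-oxide does, or the p-alkoxybenzylic propargylic C–O bond may ionise. Fallback, from 12 and back at 13: turn the likely side reaction into the route. Without N-oxide, PtCl2 in toluene cyclises 12 to the chromene (2S)-5,7-bis(benzyloxy)-2-[4-(benzyloxy)phenyl]-6-{(2S,4R)-7-(benzyloxy)-2-[4-(benzyloxy)phenyl]chroman-4-yl}-2H-chromene F8. Hydroboration–oxidation (BH3·THF, then NaOH/H2O2) puts the hydroxyl on C3 anti to the 2-aryl group and gives the 2,3-trans alcohol (2R,3S)-5,7-bis(benzyloxy)-2-[4-(benzyloxy)phenyl]-6-{(2S,4R)-7-(benzyloxy)-2-[4-(benzyloxy)phenyl]chroman-4-yl}chroman-3-ol F9. Dess–Martin periodinane oxidises it to 13, which continues with step 9.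

Step 6. Three phenols compete, and the oxyphosphonium of an electron-rich benzylic alcohol can ionise and erode the new centre. Fallback, from 5 and 6 and back at 12: fix the para oxygen before the coupling. 6 is monosilylated (TIPSCl, imidazole) to 5-[(triisopropylsilyl)oxy]benzene-1,3-diol F4. Friedel–Crafts reaction with 5 under the step 3 conditions goes between the two hydroxyls, away from the silyl ether, and gives 2-{(2S,4R)-7-(benzyloxy)-2-[4-(benzyloxy)phenyl]chroman-4-yl}-5-[(triisopropylsilyl)oxy]benzene-1,3-diol F5. BnBr/K2CO3 gives (2S,4R)-7-(benzyloxy)-2-[4-(benzyloxy)phenyl]-4-{2,6-bis(benzyloxy)-4-[(triisopropylsilyl)oxy]phenyl}chroman F6, and TBAF frees the single phenol 3,5-bis(benzyloxy)-4-{(2S,4R)-7-(benzyloxy)-2-[4-(benzyloxy)phenyl]chroman-4-yl}phenol F7. Mitsunobu reaction of this phenol with 10 then gives 12 with no choice of oxygen.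

Step 2. The resolution caps the yield at 50 % and needs a high selectivity factor on this substrate. Fallback, from 1 and back at 5: set C2 by catalytic asymmetric conjugate addition. 1 is condensed with DMF dimethyl acetal to (E)-1-[4-(benzyloxy)-2-hydroxyphenyl]-3-(dimethylamino)prop-2-en-1-one F1, which closes with HCl to 7-(benzyloxy)-4H-chromen-4-one F2. Conjugate addition of 4-(benzyloxy)phenylboronic acid with Pd(OCOCF3)2 and (R)-t-BuPyOx (antipode assigned by analogy with cyclic enones) gives (2S)-7-(benzyloxy)-2-[4-(benzyloxy)phenyl]chroman-4-one F3. NaBH4 reduces this cis-selectively to 5.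

**Further compounds**
F1 | step 2 | (E)-1-[4-(benzyloxy)-2-hydroxyphenyl]-3-(dimethylamino)prop-2-en-1-one | CN(C)/C=C/C(=O)c1ccc(OCc2ccccc2)cc1O
F2 | step 2 | 7-(benzyloxy)-4H-chromen-4-one | O=c1ccoc2cc(OCc3ccccc3)ccc12
F3 | step 2 | (2S)-7-(benzyloxy)-2-[4-(benzyloxy)phenyl]chroman-4-one | c1ccccc1COc1ccc([C@@H]2CC(=O)c3ccc(OCc4ccccc4)cc3O2)cc1
F4 | step 6 | 5-[(triisopropylsilyl)oxy]benzene-1,3-diol | CC(C)[Si](Oc1cc(O)cc(O)c1)(C(C)C)C(C)C
F5 | step 6 | 2-{(2S,4R)-7-(benzyloxy)-2-[4-(benzyloxy)phenyl]chroman-4-yl}-5-[(triisopropylsilyl)oxy]benzene-1,3-diol | c1ccccc1COc1ccc([C@@H]2C[C@@H](c3c(O)cc(O[Si](C(C)C)(C(C)C)C(C)C)cc3O)c3ccc(OCc4ccccc4)cc3O2)cc1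
F6 | step 6 | (2S,4R)-7-(benzyloxy)-2-[4-(benzyloxy)phenyl]-4-{2,6-bis(benzyloxy)-4-[(triisopropylsilyl)oxy]phenyl}chroman | c1ccccc1COc1ccc([C@@H]2C[C@@H](c3c(OCc4ccccc4)cc(O[Si](C(C)C)(C(C)C)C(C)C)cc3OCc3ccccc3)c3ccc(OCc4ccccc4)cc3O2)cc1
F7 | step 6 | 3,5-bis(benzyloxy)-4-{(2S,4R)-7-(benzyloxy)-2-[4-(benzyloxy)phenyl]chroman-4-yl}phenol | c1ccccc1COc1ccc([C@@H]2C[C@@H](c3c(OCc4ccccc4)cc(O)cc3OCc3ccccc3)c3ccc(OCc4ccccc4)cc3O2)cc1
F8 | step 8 | (2S)-5,7-bis(benzyloxy)-2-[4-(benzyloxy)phenyl]-6-{(2S,4R)-7-(benzyloxy)-2-[4-(benzyloxy)phenyl]chroman-4-yl}-2H-chromene | c1ccccc1COc1ccc([C@@H]2C[C@@H](c3c(OCc4ccccc4)cc4c(c3OCc3ccccc3)C=C[C@@H](c3ccc(OCc5ccccc5)cc3)O4)c3ccc(OCc4ccccc4)cc3O2)cc1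
F9 | step 8 | (2R,3S)-5,7-bis(benzyloxy)-2-[4-(benzyloxy)phenyl]-6-{(2S,4R)-7-(benzyloxy)-2-[4-(benzyloxy)phenyl]chroman-4-yl}chroman-3-ol | c1ccccc1COc1ccc([C@@H]2C[C@@H](c3c(OCc4ccccc4)cc4c(c3OCc3ccccc3)C[C@H](O)[C@@H](c3ccc(OCc5ccccc5)cc3)O4)c3ccc(OCc4ccccc4)cc3O2)cc1
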